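**Remark.** The target has no stereocentre, so all SMILES strings are written without stereodescriptors. Atom labels used throughout: ring A is the pentasubstituted ring, with C1 (bearing the hydroxymethyl carbon C8), C2 (bearing the bridging methylene C7), C3 (Br), C4 (OH), C5 (OH) and C6 (H). Ring B has C1' (bonded to C7), C2' (H), C3' (OH), C4' (OH), C5' (Br) and C6' (H).

## Analysis of the target

The target 12 is a diarylmethane in which ring A and ring B are joined through C7. There is no stereocentre and no ring to close, so the problem is purely regiochemical. Ring A carries five different substituents in unbroken sequence (C8 on C1, C7 on C2, Br on C3, OH on C4, OH on C5), and C2 is the most hindered carbon, lying between the hydroxymethyl group and bromine. Both rings are the same 3-bromo-4,5-dihydroxybenzyl unit, so the molecule is formally a dimer in which C7 of one unit is bonded to C2 of the other; substitution chemistry therefore has little to tell the two rings, or the free positions of ring A, apart. The sensitive groups are the two catechols (air oxidation), the p-hydroxybenzyl alcohol at C1 (ionisation to a p-quinone methide, then etherification or self-alkylation) and the two aryl bromides (metal–halogen exchange, hydrogenolysis). The feature that the route exploits is the neighbouring pair C2 (carbon substituent) and C3 (bromine) on ring A, with the C4 oxygen directly beside C3. This is the pattern left when a carbon nucleophile and then an electrophile add across a C2≡C3 aryne that has an alkoxy group on the carbon next to C3. All five oxygens are carried as methyl ethers, the only protecting group that tolerates the organolithium and organomagnesium chemistry and can be removed in one operation.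

## Retrosynthetic reasoning

**From 12 to 10.** The five O–CH3 bonds of pentamethyl ether 10 are cut; no skeletal bond is touched. A Lewis-acid ether cleavage frees the four phenols and turns the benzylic methyl ether into benzylic bromide 11. Because 11 is a p-hydroxybenzyl bromide, water replaces the bromide on work-up. The gain is that every earlier intermediate is a robust, non-phenolic ether.

**From 10 to 2 and 6.** The C2–C7 bond and the C3–Br bond are cut together. These two bonds sit on neighbouring carbons, and C2 is the position no substitution reaction reaches selectively, so both are formed across aryne 8 (C2≡C3). The forward reaction needs a benzylic carbon nucleophile (Grignard reagent 6, the complete ring B with C7) to add at C2, giving arylmagnesium 9 with the metal on C3, which an electrophilic bromine donor then brominates. The C4 methoxy group beside the triple bond sends the nucleophile to the distal carbon C2. Aryne 8 comes from aryl bromide 2 through aryllithium 7. In 2 the bromine is on C2 and its only ortho hydrogen is on C3, flanked by Br and the C4 methoxy group, so only one aryne can form. In net terms the bromine of 2 moves from C2 to C3 and the benzyl group takes its place. Cutting the other aryl–CH2 bond (C7–C1') instead would leave the whole substitution problem of ring A unsolved.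

**From 6 to 3.** The C7–Mg bond is cut back to benzylic chloride 5 (magnesium insertion), the C–Cl bond to alcohol 4, and 4 to aldehyde 3 by reduction. These are functional-group changes on a commercial ring B building block that already carries the C5' bromine in the right place.

**From 2 to 1.** The O–CH3 bond of the benzylic ether is cut. Commercial alcohol 1 is methylated so that no acidic OH and no alkoxide sits beside the aryne, and so that the C8 oxygen shares the protecting group of the phenols.

## Alternatives that were turned down

**Alternative 1:** the textbook Friedel–Crafts benzylation, cutting only C2–C7. Acid would ionise alcohol 4 (or chloride 5) and the cation would alkylate C2 of a second 3-bromo-4,5-dimethoxybenzyl unit; in the simplest form 4 alkylates itself to give alcohol A1, the tetramethyl ether of the target. It was turned down for three reasons: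
- Nucleophile and electrophile precursor are the same kind of molecule, and A1 still has an ionisable benzylic alcohol and free ring positions, so chain growth to trimers and macrocyclic oligomers has no reason to stop at the dimer.
- C2 is para to the C5 methoxy group but lies between Br and the side chain, while C6 is unhindered, so regioisomer A2 should compete.
- Nothing in the substrate decides either selectivity, and the approach does not use the structure.

**Alternative 2:** aryllithium addition and late bromination, cutting C2–C7 by carbonyl addition and C3–Br by electrophilic substitution. Bromine–lithium exchange on 2, addition to aldehyde 3 (carbinol A3) and ionic hydrogenation would give diarylmethane A4, which would then be brominated. It was turned down for three reasons: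
- The bromine of 2 is spent on the C–C bond and has to be brought back next door by electrophilic substitution. In A4 the most activated free position is C6' of ring B (para to the C3' methoxy group), followed by C6 of ring A, whereas C3 is wedged between a methoxy group and the benzyl group.
- The acid of the deoxygenation step would let the diarylmethyl cation be captured by the neighbouring methoxymethyl oxygen.
- It takes three steps for what the aryne does in one and ends with an unsolved regiochemical problem.

**Alternative 3:** de novo construction of ring A by Diels–Alder reaction and aromatisation, forming C2–C3 and C1–C6. Alkynoate A5 and diene A6 would give cyclohexa-1,4-diene A7, and dehydrogenation with desilylation would give catechol ester A8; bromination, ester reduction and demethylation would follow. It was turned down for three reasons: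
- The cycloaddition places the substituents on C1, C2, C4 and C5 but leaves C3 as CH, so the bromine again depends on an electrophilic substitution with no control.
- The CH2 of A5 is both benzylic and propargylic to an ynoate and should isomerise to the allenoate with the mildest base.
- The sequence is longer (two to three steps to A5, then cycloaddition, aromatisation, bromination, reduction and deprotection).

Key step: step 5

## Route

Step 1
Reactants: 1 (2-bromo-4,5-dimethoxyphenyl)methanol
Product: 2 1-bromo-4,5-dimethoxy-2-(methoxymethyl)benzene
Conditions: NaH, MeI, THF, 0 °C to rt
Reagents that add atoms: iodomethane, CI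
Why: Williamson ether synthesis on a primary benzylic alkoxide; the aryl bromide and aryl ethers are inert, and the methyl ether removes the acidic OH before the aryne step.

Step 2
Reactants: 3 3-bromo-4,5-dimethoxybenzaldehyde
Product: 4 (3-bromo-4,5-dimethoxyphenyl)methanol
Conditions: NaBH4, MeOH, 0 °C
Reagents that add atoms: none
Why: Hydride reduction of an aromatic aldehyde; the aryl bromide is untouched by borohydride.

Step 3
Reactants: 4 (3-bromo-4,5-dimethoxyphenyl)methanol
Product: 5 1-bromo-5-(chloromethyl)-2,3-dimethoxybenzene
Conditions: SOCl2, CH2Cl2, 0 °C to rt
Reagents that add atoms: thionyl chloride, O=S(Cl)Cl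
Why: Chlorodehydroxylation through the chlorosulfite; the chloride is chosen over the bromide because it couples less with its own Grignard reagent in the next step.

Step 4
Reactants: 5 1-bromo-5-(chloromethyl)-2,3-dimethoxybenzene
Product: 6 (3-bromo-4,5-dimethoxybenzyl)magnesium chloride (titrated solution, used as such)
Conditions: Mg turnings (excess), 2-MeTHF, 0 °C, slow addition of 5
Reagents that add atoms: magnesium, [Mg]
Why: Magnesium inserts into a benzylic C–Cl bond far faster than into an electron-rich aryl C–Br bond, as in the known bromobenzylmagnesium halides; low temperature, dilution and excess metal should limit Wurtz coupling.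

Step 5
Reactants: 2 1-bromo-4,5-dimethoxy-2-(methoxymethyl)benzene; 6 (3-bromo-4,5-dimethoxybenzyl)magnesium chloride
Product: 10 3-bromo-4-[(3-bromo-4,5-dimethoxyphenyl)methyl]-1,2-dimethoxy-5-(methoxymethyl)benzene, via aryllithium 7 (not isolated), via aryne 8 (not isolated), via arylmagnesium chloride 9 (not isolated)
Conditions: lithium 2,2,6,6-tetramethylpiperidide (LiTMP, 1.05 equiv, from TMPH and n-BuLi), THF, −78 °C; then 6 (2.5 equiv), −78 °C to rt; then inverse addition to BrCCl2CCl2Br (excess), −78 °C to rt
Reagents that add atoms: 1,2-dibromo-1,1,2,2-tetrachloroethane, BrC(Cl)(Cl)C(Cl)(Cl)Br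
Why: LiTMP removes the only hydrogen ortho to bromine in 2 (C3–H, acidified by the flanking Br and C4 methoxy group) to give aryllithium 7, which should persist at −78 °C as doubly flanked 2-bromoaryllithiums do; once 6 is present and the mixture is warmed, metal bromide is lost and aryne 8 (C2≡C3) forms in the presence of its nucleophile. The benzylic carbon of 6 should add at C2 and leave the metal on C3 as arylmagnesium 9, because the σ-withdrawing C4 methoxy group distorts and polarises the aryne so that the distal carbon C2 is the electrophilic one and the developing carbanion sits beside oxygen; the ether oxygen of the C1 methoxymethyl group can in addition hold magnesium on the C2 side. 9 is then brominated at C3 by the bromine donor with loss of tetrachloroethene, so that bromine leaves C2 and returns on C3 while the benzyl group takes its place. The closest known reaction type is the three-component aryne coupling in which an allyl, aryl or alkyl Grignard reagent adds meta to the alkoxy group of a 3-alkoxybenzyne and the resulting arylmagnesium is trapped by an electrophile such as a halogen donor. No ring is closed and no stereocentre is formed. The step needs regioselectivity (C2 against C3 for the carbon nucleophile), secured by the C4 methoxy group, and chemoselectivity (the aryl bromide of 6 must survive), secured by consuming the amide base before 6 is added and by the slowness of aryl bromide–arylmagnesium exchange at or below room temperature. Because the other neighbour of the C–Br carbon of 2 is the substituted C1, no second aryne can form.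

Step 6
Reactants: 10 3-bromo-4-[(3-bromo-4,5-dimethoxyphenyl)methyl]-1,2-dimethoxy-5-(methoxymethyl)benzene
Product: 12 5-hydroxyisoavrainvilleol, 3-bromo-4-[(3-bromo-4,5-dihydroxyphenyl)methyl]-5-(hydroxymethyl)benzene-1,2-diol, via benzylic bromide 11 (not isolated)
Conditions: BBr3 (excess), CH2Cl2, −78 °C to rt; then acetone/H2O, NaHCO3, 0 °C to rt, under argon, no alcohol solvents
Reagents that add atoms: water, O
Why: Lewis-acid ether cleavage frees the four phenols and converts the benzylic methyl ether into benzylic bromide 11; 11 is a p-hydroxybenzyl bromide (C4–OH para to C1) and should be hydrolysed on buffered aqueous work-up through the p-quinone methide, which water captures at C8. The aryl bromides and the diarylmethane are inert to BBr3.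

## Compound list

1 | (2-bromo-4,5-dimethoxyphenyl)methanol | OCc1cc(OC)c(OC)cc1Br | starting material
2 | 1-bromo-4,5-dimethoxy-2-(methoxymethyl)benzene | COCc1cc(OC)c(OC)cc1Br | intermediate
3 | 3-bromo-4,5-dimethoxybenzaldehyde | O=Cc1cc(OC)c(OC)c(Br)c1 | starting material
4 | (3-bromo-4,5-dimethoxyphenyl)methanol | OCc1cc(OC)c(OC)c(Br)c1 | intermediate
5 | 1-bromo-5-(chloromethyl)-2,3-dimethoxybenzene | ClCc1cc(OC)c(OC)c(Br)c1 | intermediate
6 | (3-bromo-4,5-dimethoxybenzyl)magnesium chloride | Cl[Mg]Cc1cc(OC)c(OC)c(Br)c1 | intermediate
7 | [2-bromo-5,6-dimethoxy-3-(methoxymethyl)phenyl]lithium | COCc1cc(OC)c(OC)c([Li])c1Br | intermediate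
8 | 3,4-dimethoxy-6-(methoxymethyl)benzyne (1,2-didehydro-3,4-dimethoxy-6-(methoxymethyl)benzene) | COCC1=CC(OC)=C(OC)C#C1 | intermediate
9 | {2-[(3-bromo-4,5-dimethoxyphenyl)methyl]-5,6-dimethoxy-3-(methoxymethyl)phenyl}magnesium chloride | COCc1cc(OC)c(OC)c([Mg]Cl)c1Cc1cc(OC)c(OC)c(Br)c1 | intermediate
10 | 3-bromo-4-[(3-bromo-4,5-dimethoxyphenyl)methyl]-1,2-dimethoxy-5-(methoxymethyl)benzene | COCc1cc(OC)c(OC)c(Br)c1Cc1cc(OC)c(OC)c(Br)c1 | intermediate
11 | 3-bromo-4-[(3-bromo-4,5-dihydroxyphenyl)methyl]-5-(bromomethyl)benzene-1,2-diol | BrCc1cc(O)c(O)c(Br)c1Cc1cc(O)c(O)c(Br)c1 | intermediate
12 | 5-hydroxyisoavrainvilleol, 3-bromo-4-[(3-bromo-4,5-dihydroxyphenyl)methyl]-5-(hydroxymethyl)benzene-1,2-diol | OCc1cc(O)c(O)c(Br)c1Cc1cc(O)c(O)c(Br)c1 | target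

## Step count and risks

Total step count: 6. Longest linear sequence: 5 steps (3 to 4 to 5 to 6 to 10 to 12); the branch from 1 to 2 is one step.

**Step 5 (key step).** Four processes could spoil it:
- loss of regiocontrol in the addition to 8, since C2 is the hindered carbon beside the methoxymethyl group;
- loss of lithium bromide from 7 before 6 is present, after which the amide or a second aryl anion would add to the aryne;
- protonation of 9 by the liberated amine before the bromine donor arrives;
- reaction of the benzylic Grignard reagent through its ortho carbon.

The fallback keeps the bromine where commerce already put it and makes C2–C7 by cross-coupling. It sets out from 4 and 5 and returns at 10. Alcohol 4 would be methylated (NaH, MeI) to 1-bromo-2,3-dimethoxy-5-(methoxymethyl)benzene F1. F1 would be metalated at C2, its only position ortho to bromine, with in situ trapping (LiTMP, ZnCl2, THF, −78 °C) and iodinated (I2) to 3-bromo-2-iodo-4,5-dimethoxy-1-(methoxymethyl)benzene F2. Chloride 5 would be converted with Zn dust and LiCl in THF into (3-bromo-4,5-dimethoxybenzyl)zinc chloride F3, a reagent type that tolerates aryl bromides. Negishi coupling of F2 with F3 (Pd(PPh3)4, THF, 25 to 50 °C) should take place at the C–I bond in preference to both C–Br bonds and give 10.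

**Step 6.** The benzylic bromide 11 and the product are p-hydroxybenzyl electrophiles, so Friedel–Crafts-type self-alkylation through the quinone methide could compete with hydrolysis. Air oxidation of the catechols at basic pH is a second hazard. The fallback moves C8 to the aldehyde oxidation level, where no benzylic leaving group exists during demethylation; it sets out from 10 and returns at 12. DDQ (CH2Cl2/H2O, 0 °C) should oxidise the benzylic methyl ether, activated by the para C4 methoxy group and by its own oxygen, to 3-bromo-2-[(3-bromo-4,5-dimethoxyphenyl)methyl]-4,5-dimethoxybenzaldehyde F4. The diarylmethane C7, twisted out of conjugation by its two ortho neighbours, should be slower to react, although over-oxidation there remains the risk of this fallback. BBr3 (CH2Cl2) would then give 3-bromo-2-[(3-bromo-4,5-dihydroxyphenyl)methyl]-4,5-dihydroxybenzaldehyde F5, and NaBH4 (THF/H2O, 0 °C, neutral work-up) would give 12.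

**Step 4.** Wurtz-type homocoupling of the electron-rich benzylic chloride at the metal surface, or competing insertion into the aryl C–Br bond, would lower the titre of 6. The fallback gives up the benzylic organometallic and brings C7 in as the electrophilic carbonyl carbon of 3; it sets out from 4 and 3 and returns at 10. Ether F1 (made from 4 as described under step 5) would be magnesiated at C2 with in situ transmetalation (LiTMP, MgCl2, THF, −78 °C) and added to aldehyde 3 to give racemic [2-bromo-3,4-dimethoxy-6-(methoxymethyl)phenyl](3-bromo-4,5-dimethoxyphenyl)methanol F6. Ionic hydrogenation (Et3SiH in excess, TFA, CH2Cl2, 0 °C) would then give 10.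

## Further compounds

F1 | step 5 | 1-bromo-2,3-dimethoxy-5-(methoxymethyl)benzene | COCc1cc(OC)c(OC)c(Br)c1
F2 | step 5 | 3-bromo-2-iodo-4,5-dimethoxy-1-(methoxymethyl)benzene | COCc1cc(OC)c(OC)c(Br)c1I
F3 | step 5 | (3-bromo-4,5-dimethoxybenzyl)zinc chloride | Cl[Zn]Cc1cc(OC)c(OC)c(Br)c1
F4 | step 6 | 3-bromo-2-[(3-bromo-4,5-dimethoxyphenyl)methyl]-4,5-dimethoxybenzaldehyde | O=Cc1cc(OC)c(OC)c(Br)c1Cc1cc(OC)c(OC)c(Br)c1
F5 | step 6 | 3-bromo-2-[(3-bromo-4,5-dihydroxyphenyl)methyl]-4,5-dihydroxybenzaldehyde | O=Cc1cc(O)c(O)c(Br)c1Cc1cc(O)c(O)c(Br)c1
F6 | step 4 | [2-bromo-3,4-dimethoxy-6-(methoxymethyl)phenyl](3-bromo-4,5-dimethoxyphenyl)methanol (racemic) | COCc1cc(OC)c(OC)c(Br)c1C(O)c1cc(OC)c(OC)c(Br)c1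
A1 | alternative 1 | [3-bromo-2-[(3-bromo-4,5-dimethoxyphenyl)methyl]-4,5-dimethoxyphenyl]methanol | OCc1cc(OC)c(OC)c(Br)c1Cc1cc(OC)c(OC)c(Br)c1
A2 | alternative 1 | [5-bromo-2-[(3-bromo-4,5-dimethoxyphenyl)methyl]-3,4-dimethoxyphenyl]methanol | OCc1cc(Br)c(OC)c(OC)c1Cc1cc(OC)c(OC)c(Br)c1
A3 | alternative 2 | (3-bromo-4,5-dimethoxyphenyl)[4,5-dimethoxy-2-(methoxymethyl)phenyl]methanol (racemic) | COCc1cc(OC)c(OC)cc1C(O)c1cc(OC)c(OC)c(Br)c1
A4 | alternative 2 | 1-bromo-5-[[4,5-dimethoxy-2-(methoxymethyl)phenyl]methyl]-2,3-dimethoxybenzene | COCc1cc(OC)c(OC)cc1Cc1cc(OC)c(OC)c(Br)c1
A5 | alternative 3 | methyl 4-(3-bromo-4,5-dimethoxyphenyl)but-2-ynoate | COC(=O)C#CCc1cc(OC)c(OC)c(Br)c1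
A6 | alternative 3 | 2,3-bis(trimethylsilyloxy)buta-1,3-diene | C=C(O[Si](C)(C)C)C(=C)O[Si](C)(C)C
A7 | alternative 3 | methyl 2-[(3-bromo-4,5-dimethoxyphenyl)methyl]-4,5-bis(trimethylsilyloxy)cyclohexa-1,4-diene-1-carboxylate | COC(=O)C1=C(Cc2cc(OC)c(OC)c(Br)c2)CC(O[Si](C)(C)C)=C(O[Si](C)(C)C)C1
A8 | alternative 3 | methyl 2-[(3-bromo-4,5-dimethoxyphenyl)methyl]-4,5-dihydroxybenzoate | COC(=O)c1cc(O)c(O)cc1Cc1cc(OC)c(OC)c(Br)c1
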